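Everything rests on reading ring A of the C6-linked acacetin half (unit 1) as a benzannulation product. C5(OH), C6(aryl), C7(O) and C8(H) are the four carbons of a squarate-derived cyclobutenone, and the C8a=C4a bond is the C2=C3 alkene of a ready-made 6-anisyl-γ-pyranone. One heating operation opens the four-membered ring to a ketene and closes it on pyranone C3. This forms C4a–C5, ring A and the chelated 5-OH, while the crowded C6–C8'' bond and the 6-linkage are already in place. The precursor is a 2-aryl-3-isopropoxy-4-(4-oxopyran-2-yl)cyclobutenone whose phloroglucinol-derived aryl group carries one MOM and two benzyl ethers. Ring C of unit 2 is grown afterwards on the MOM oxygen.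

Key step: step 9

Assumption: the target SMILES holds no stereocentre and gives no sense for the C6–C8'' axis, so all biaryls are made as racemates about that axis.

Design notes:
- The oxygen that becomes O1'' stays capped as its MOM ether until after the key step, because a free phenol ortho to the ketene-bearing carbon would lactonise the ketene.
- To protect that acetal, the squarate adduct is activated with (CF3CO)2O instead of mineral acid, and the chlorination is buffered.
- The C4–H of the pyranyl cyclobutenone is doubly activated, so the coupling and the thermolysis are run without base.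

Step 1
Reactants: 1 3,5-bis(benzyloxy)phenol
Product: 2 1,3-bis(benzyloxy)-5-(methoxymethoxy)benzene
Conditions: MOMCl (1.3 equiv), iPr2NEt (1.6 equiv), CH2Cl2, 0 °C → rt
Reagents that add atoms: chloromethyl methyl ether, COCCl
Why: Williamson-type O-alkylation of the only phenol puts the strongest ortho-directing group on the oxygen that will become O1'' and keeps that oxygen distinguishable from the two benzyl-capped ones.

Step 2
Reactants: 2 1,3-bis(benzyloxy)-5-(methoxymethoxy)benzene; 3 diisopropyl squarate
Product: 7 3-[2,4-bis(benzyloxy)-6-(methoxymethoxy)phenyl]-4-isopropoxycyclobut-3-ene-1,2-dione, via aryllithium 4 (not isolated), via lithium alkoxide adduct 5 (not isolated), via tertiary trifluoroacetate 6 (not isolated)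
Conditions: n-BuLi (1.05 equiv), THF, 0 °C, 1 h; cannulate into 3 (1.1 equiv), THF, −78 °C; (CF3CO)2O (1.2 equiv), −78 °C; aq. NaHCO3, → rt
Reagents that add atoms: water, O
Why: Directed ortho-metalation at either of the two equivalent sites flanked by the chelating OMOM group and an OBn group, 1,2-addition of the aryllithium to a squarate carbonyl (little affected by ortho substituents) and trifluoroacetate-assisted ionisation with hydrolytic loss of isopropanol form the standard squarate-to-cyclobutenedione sequence, here in its aprotic version so that the MOM acetal is not endangered.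

Step 3
Reactants: 7 3-[2,4-bis(benzyloxy)-6-(methoxymethoxy)phenyl]-4-isopropoxycyclobut-3-ene-1,2-dione
Product: 8 2-[2,4-bis(benzyloxy)-6-(methoxymethoxy)phenyl]-4-hydroxy-3-isopropoxycyclobut-2-en-1-one (racemic)
Conditions: LiAlH(OtBu)3 (1.1 equiv), THF, −78 → −20 °C; H2O
Reagents that add atoms: none
Why: Chemoselective 1,2-reduction with a bulky hydride goes to the carbonyl next to C–OiPr, which is a true ketone remote from the aryl group, and not to the vinylogous ester carbonyl next to C–aryl, and the new carbinol centre is racemic and is erased in step 9.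

Step 4
Reactants: 8 2-[2,4-bis(benzyloxy)-6-(methoxymethoxy)phenyl]-4-hydroxy-3-isopropoxycyclobut-2-en-1-one
Product: 10 2-[2,4-bis(benzyloxy)-6-(methoxymethoxy)phenyl]-4-chloro-3-isopropoxycyclobut-2-en-1-one (racemic), via chlorosulfite 9 (not isolated)
Conditions: SOCl2 (1.2 equiv), 2,6-lutidine (1.5 equiv), CH2Cl2, −20 → 0 °C
Reagents that add atoms: thionyl chloride, O=S(Cl)Cl
Why: Deoxychlorination through the chlorosulfite is the usual entry to 4-chlorocyclobutenones, the hindered pyridine base binds HCl before it can attack the MOM acetal, the centre stays racemic, and an allylically transposed chloride would do no harm because it ionises to the same π-allyl complex in step 8.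

Step 5
Reactants: 11 (E)-4-methoxybut-3-en-2-one; 12 4-methoxybenzoyl chloride
Product: 15 2-(4-methoxyphenyl)-4H-pyran-4-one, via lithium dienolate 13 (not isolated), via methoxy enedione 14 (not isolated)
Conditions: 11 (2.1 equiv), LiN(SiMe3)2 (2.1 equiv), THF, −78 °C; 12 (1.0 equiv), −78 °C; aq. NH4Cl; crude 14, CF3CO2H (cat.), toluene, rt
Reagents that add atoms: none
Why: C-acylation of the kinetic dienolate of a vinylogous ester by an aroyl chloride (the second equivalent of dienolate absorbs the acidic diketone proton) followed by acid-catalysed 6-endo addition–elimination with loss of methanol is an established γ-pyranone synthesis for 2-aryl members.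

Step 6
Reactants: 15 2-(4-methoxyphenyl)-4H-pyran-4-one
Product: 17 2-iodo-6-(4-methoxyphenyl)-4H-pyran-4-one, via dipyranylzinc 16 (not isolated)
Conditions: TMP2Zn·2MgCl2·2LiCl (0.6 equiv; TMP = 2,2,6,6-tetramethylpiperidide), THF, −30 → 0 °C; I2 (1.3 equiv), THF, 0 °C → rt
Reagents that add atoms: iodine, [I][I]
Why: In this directed zincation and iodolysis MgCl2 occupies the carbonyl oxygen, which switches off carbonyl-guided attack at C3 and C5 and leaves the most acidic ring proton, C6–H next to O1, for the amide, as is established for C2 of chromones and for γ-pyranones, while the covalent carbon–zinc bond avoids the ring opening that lithiated pyranones suffer.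

Step 7
Reactants: 17 2-iodo-6-(4-methoxyphenyl)-4H-pyran-4-one
Product: 18 2-(4-methoxyphenyl)-6-(tributylstannyl)-4H-pyran-4-one
Conditions: (Bu3Sn)2 (1.5 equiv), Pd(PPh3)4 (5 mol %), toluene, 100 °C
Reagents that add atoms: hexabutylditin, CCCC[Sn](CCCC)(CCCC)[Sn](CCCC)(CCCC)CCCC
Why: Palladium-catalysed stannylation of an electron-poor alkenyl or heteroaryl iodide with a distannane (oxidative addition, tin–tin transmetalation, reductive elimination) is general, and the excess of distannane outruns homocoupling of 17 with 18.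

Step 8
Reactants: 10 2-[2,4-bis(benzyloxy)-6-(methoxymethoxy)phenyl]-4-chloro-3-isopropoxycyclobut-2-en-1-one; 18 2-(4-methoxyphenyl)-6-(tributylstannyl)-4H-pyran-4-one
Product: 19 2-[2,4-bis(benzyloxy)-6-(methoxymethoxy)phenyl]-3-isopropoxy-4-[6-(4-methoxyphenyl)-4-oxo-4H-pyran-2-yl]cyclobut-2-en-1-one (racemic at C4)
Conditions: 18 (1.1 equiv), Pd2(dba)3 (2.5 mol %), P(2-furyl)3 (10 mol %), CuI (10 mol %), dioxane, 50 °C, no base
Reagents that add atoms: none
Why: In this Stille coupling of a 4-chlorocyclobutenone zerovalent palladium ionises the allylic α-keto chloride to an η3-oxocyclobutenyl complex, the weakly donating furylphosphine and CuI speed up transfer of the electron-poor pyranyl group from tin, and reductive elimination takes the open CH terminus instead of the carbon that bears the 2,6-dioxygenated aryl group, giving racemic C4 in a neutral medium that leaves the acidic C4–H in place.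

Step 9
Reactants: 19 2-[2,4-bis(benzyloxy)-6-(methoxymethoxy)phenyl]-3-isopropoxy-4-[6-(4-methoxyphenyl)-4-oxo-4H-pyran-2-yl]cyclobut-2-en-1-one
Product: 22 6-[2,4-bis(benzyloxy)-6-(methoxymethoxy)phenyl]-5-hydroxy-7-isopropoxy-4'-methoxyflavone, via dienylketene 20 (not isolated), via 4aH-chromenedione 21 (not isolated)
Conditions: toluene (dry, degassed, 0.01 M), 110 °C, silylated glassware, no additive
Reagents that add atoms: none
Why: Heat breaks the C1–C4 σ bond of the cyclobutenone (future C5 and C8) in a conrotatory 4π electrocyclic opening, and because this opening is reversible the unproductive ketene with the pyranyl group turned outward drains back through 19 into ketene 20, in which the π-accepting pyranyl group lies cis to the ketene chain. Ketene 20 then closes the six-membered carbocycle, ring A of unit 1, by a disrotatory 6π electrocyclisation in which the electrophilic ketene carbon C5 bonds to the nucleophilic enol-ether carbon C3 of the pyranone (C4a), a matched polarity, to give dienone 21. The C4a–H of 21 lies between two carbonyl groups, so enolisation to the hydrogen-bonded 5-OH phenol 22 should be fast and irreversible and should pull all preceding equilibria forward. The closest known reaction type is the thermal ring expansion of 4-aryl-, 4-heteroaryl- and 4-alkenylcyclobutenones to phenols (Moore-type rearrangement, also the closing stage of the Danheiser benzannulation). No stereocentre is created, since C4 of 19 and C4a of 21 both end as sp2 carbons and the C6–C8'' axis arises as a racemate. The selectivity needed is the site of closure, which the substrate secures because the attachment atom C8a has only O1 and C4a as ring neighbours and both ortho carbons of the C6 aryl group are substituted, while dry, dilute, base-free conditions suppress ketene capture and a prototropic shift of C4–H.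

Step 10
Reactants: 22 6-[2,4-bis(benzyloxy)-6-(methoxymethoxy)phenyl]-5-hydroxy-7-isopropoxy-4'-methoxyflavone
Product: 23 6-[2,4-bis(benzyloxy)-6-hydroxyphenyl]-5-hydroxy-7-isopropoxy-4'-methoxyflavone
Conditions: p-TsOH·H2O (0.2 equiv), MeOH–CH2Cl2, 40 °C
Reagents that add atoms: none
Why: Acid-catalysed acetal exchange with methanol removes only the MOM group, since benzyl, isopropyl and methyl aryl ethers and the flavone core are inert to catalytic sulfonic acid, and it frees the one oxygen destined to be O1''.

Step 11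
Reactants: 23 6-[2,4-bis(benzyloxy)-6-hydroxyphenyl]-5-hydroxy-7-isopropoxy-4'-methoxyflavone; 24 methyl 3-(4-methoxyphenyl)propiolate
Product: 25 methyl (Z)-3-{3,5-bis(benzyloxy)-2-[5-hydroxy-7-isopropoxy-2-(4-methoxyphenyl)-4-oxo-4H-chromen-6-yl]phenoxy}-3-(4-methoxyphenyl)acrylate
Conditions: 24 (2 equiv), Cs2CO3 (0.3 equiv), DMF, 70 °C
Reagents that add atoms: none
Why: Base-catalysed oxa-Michael addition of a phenoxide to an alkynoate should involve only the more acidic non-chelated phenol, because the 5-OH is tied to C4=O by a hydrogen bond and walled in by the C6 aryl group, anti addition places aryloxy and ester groups cis (Z), and any E isomer can be carried along since this push–pull alkene equilibrates under the acid of step 13.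

Step 12
Reactants: 25 methyl (Z)-3-aryloxy-3-(4-methoxyphenyl)acrylate described in step 11
Product: 26 (Z)-3-{3,5-bis(benzyloxy)-2-[5-hydroxy-7-isopropoxy-2-(4-methoxyphenyl)-4-oxo-4H-chromen-6-yl]phenoxy}-3-(4-methoxyphenyl)acrylic acid
Conditions: LiOH·H2O (5 equiv), THF–MeOH–H2O, 40 °C; 1 M HCl to pH 3
Reagents that add atoms: lithium hydroxide, [Li+].[OH-]
Why: Saponification at the unhindered ester carbonyl is faster than hydroxide attack at the donor-flanked β-carbon, and once the carboxylate has formed the enol ether is switched off towards addition–elimination.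

Step 13
Reactants: 26 (Z)-3-aryloxy-3-(4-methoxyphenyl)acrylic acid described in step 12
Product: 28 5'',7''-bis(benzyloxy)-5-hydroxy-7-isopropoxy-4',4'''-dimethoxy-6,8''-biflavone, via mixed trifluoroacetic anhydride 27 (not isolated)
Conditions: (CF3CO)2O (3 equiv), CH2Cl2, 0 °C → rt; MeOH, aq. NaHCO3
Reagents that add atoms: none
Why: In this intramolecular Friedel–Crafts acylation through a mixed anhydride (the closure of a Ruhemann-type flavone synthesis) the acyl carbon can reach only C4a'', the sole free carbon ortho to O1'', which is further activated by the ortho 5''-OBn and para 7''-OBn groups, so the six-membered ring C of unit 2 forms with the 8''-linkage fixed under conditions mild enough for benzyl ethers, and the methanolic bicarbonate wash cleaves any aryl trifluoroacetate.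

Step 14
Reactants: 28 5'',7''-bis(benzyloxy)-5-hydroxy-7-isopropoxy-4',4'''-dimethoxy-6,8''-biflavone
Product: 29 5,7,5'',7''-tetrahydroxy-4',4'''-dimethoxy-6,8''-biflavone (CNP0226117.0)
Conditions: BCl3 (10 equiv), C6HMe5 (6 equiv), CH2Cl2, −78 °C → rt; H2O
Reagents that add atoms: none
Why: Lewis-acid ether cleavage with BCl3 removes the groups that can leave as stabilised cations (two benzyl, one isopropyl) but not unchelated aryl methyl ethers, so both anisyl OMe groups stay, and pentamethylbenzene traps benzyl cations before they can C-alkylate the phloroglucinol rings.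

Compound list
1 | 3,5-bis(benzyloxy)phenol | Oc1cc(OCc2ccccc2)cc(OCc2ccccc2)c1 | starting material
2 | 1,3-bis(benzyloxy)-5-(methoxymethoxy)benzene | COCOc1cc(OCc2ccccc2)cc(OCc2ccccc2)c1 | intermediate
3 | diisopropyl squarate | CC(C)OC1=C(OC(C)C)C(=O)C1=O | starting material
4 | [2,4-bis(benzyloxy)-6-(methoxymethoxy)phenyl]lithium | [Li]c1c(OCOC)cc(OCc2ccccc2)cc1OCc1ccccc1 | intermediate
5 | lithium 1-[2,4-bis(benzyloxy)-6-(methoxymethoxy)phenyl]-2,3-diisopropoxy-4-oxocyclobut-2-en-1-olate (racemic) | [Li]OC1(c2c(OCOC)cc(OCc3ccccc3)cc2OCc2ccccc2)C(OC(C)C)=C(OC(C)C)C1=O | intermediate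
6 | 1-[2,4-bis(benzyloxy)-6-(methoxymethoxy)phenyl]-2,3-diisopropoxy-4-oxocyclobut-2-en-1-yl trifluoroacetate (racemic) | O=C(OC1(c2c(OCOC)cc(OCc3ccccc3)cc2OCc2ccccc2)C(OC(C)C)=C(OC(C)C)C1=O)C(F)(F)F | intermediate
7 | 3-[2,4-bis(benzyloxy)-6-(methoxymethoxy)phenyl]-4-isopropoxycyclobut-3-ene-1,2-dione | CC(C)OC1=C(c2c(OCOC)cc(OCc3ccccc3)cc2OCc2ccccc2)C(=O)C1=O | intermediate
8 | 2-[2,4-bis(benzyloxy)-6-(methoxymethoxy)phenyl]-4-hydroxy-3-isopropoxycyclobut-2-en-1-one (racemic) | CC(C)OC1=C(c2c(OCOC)cc(OCc3ccccc3)cc2OCc2ccccc2)C(=O)C1O | intermediate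
9 | chlorosulfite of 8 (racemic) | CC(C)OC1=C(c2c(OCOC)cc(OCc3ccccc3)cc2OCc2ccccc2)C(=O)C1OS(=O)Cl | intermediate
10 | 2-[2,4-bis(benzyloxy)-6-(methoxymethoxy)phenyl]-4-chloro-3-isopropoxycyclobut-2-en-1-one (racemic) | CC(C)OC1=C(c2c(OCOC)cc(OCc3ccccc3)cc2OCc2ccccc2)C(=O)C1Cl | intermediate
11 | (E)-4-methoxybut-3-en-2-one | CO/C=C/C(C)=O | starting material
12 | 4-methoxybenzoyl chloride | COc1ccc(C(=O)Cl)cc1 | starting material
13 | lithium (E)-4-methoxybuta-1,3-dien-2-olate | [Li]OC(=C)/C=C/OC | intermediate
14 | (E)-5-methoxy-1-(4-methoxyphenyl)pent-4-ene-1,3-dione | CO/C=C/C(=O)CC(=O)c1ccc(OC)cc1 | intermediate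
15 | 2-(4-methoxyphenyl)-4H-pyran-4-one | COc1ccc(-c2cc(=O)cco2)cc1 | intermediate
16 | bis[6-(4-methoxyphenyl)-4-oxo-4H-pyran-2-yl]zinc | COc1ccc(-c2cc(=O)cc([Zn]c3cc(=O)cc(-c4ccc(OC)cc4)o3)o2)cc1 | intermediate
17 | 2-iodo-6-(4-methoxyphenyl)-4H-pyran-4-one | COc1ccc(-c2cc(=O)cc(I)o2)cc1 | intermediate
18 | 2-(4-methoxyphenyl)-6-(tributylstannyl)-4H-pyran-4-one | CCCC[Sn](CCCC)(CCCC)c1cc(=O)cc(-c2ccc(OC)cc2)o1 | intermediate
19 | 2-[2,4-bis(benzyloxy)-6-(methoxymethoxy)phenyl]-3-isopropoxy-4-[6-(4-methoxyphenyl)-4-oxo-4H-pyran-2-yl]cyclobut-2-en-1-one (racemic at C4) | COCOc1cc(OCc2ccccc2)cc(OCc2ccccc2)c1C1=C(OC(C)C)C(c2cc(=O)cc(-c3ccc(OC)cc3)o2)C1=O | intermediate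
20 | (3E)-2-[2,4-bis(benzyloxy)-6-(methoxymethoxy)phenyl]-3-isopropoxy-4-[6-(4-methoxyphenyl)-4-oxo-4H-pyran-2-yl]buta-1,3-dien-1-one (pyranyl group cis to the ketene chain) | O=C=C(c1c(OCOC)cc(OCc2ccccc2)cc1OCc1ccccc1)/C(OC(C)C)=C\c1cc(=O)cc(-c2ccc(OC)cc2)o1 | intermediate
21 | 6-[2,4-bis(benzyloxy)-6-(methoxymethoxy)phenyl]-7-isopropoxy-2-(4-methoxyphenyl)-4aH-chromene-4,5-dione (racemic at C4a) | COc1ccc(C2=CC(=O)C3C(=O)C(c4c(OCOC)cc(OCc5ccccc5)cc4OCc4ccccc4)=C(OC(C)C)C=C3O2)cc1 | intermediate
22 | 6-[2,4-bis(benzyloxy)-6-(methoxymethoxy)phenyl]-5-hydroxy-7-isopropoxy-4'-methoxyflavone (racemic axis) | COc1ccc(-c2cc(=O)c3c(O)c(-c4c(OCOC)cc(OCc5ccccc5)cc4OCc4ccccc4)c(OC(C)C)cc3o2)cc1 | intermediate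
23 | 6-[2,4-bis(benzyloxy)-6-hydroxyphenyl]-5-hydroxy-7-isopropoxy-4'-methoxyflavone (racemic axis) | COc1ccc(-c2cc(=O)c3c(O)c(-c4c(O)cc(OCc5ccccc5)cc4OCc4ccccc4)c(OC(C)C)cc3o2)cc1 | intermediate
24 | methyl 3-(4-methoxyphenyl)propiolate | COC(=O)C#Cc1ccc(OC)cc1 | starting material
25 | methyl (Z)-3-{3,5-bis(benzyloxy)-2-[5-hydroxy-7-isopropoxy-2-(4-methoxyphenyl)-4-oxo-4H-chromen-6-yl]phenoxy}-3-(4-methoxyphenyl)acrylate (racemic axis) | COC(=O)/C=C(\Oc1cc(OCc2ccccc2)cc(OCc2ccccc2)c1-c1c(O)c2c(=O)cc(-c3ccc(OC)cc3)oc2cc1OC(C)C)c1ccc(OC)cc1 | intermediate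
26 | (Z)-3-{3,5-bis(benzyloxy)-2-[5-hydroxy-7-isopropoxy-2-(4-methoxyphenyl)-4-oxo-4H-chromen-6-yl]phenoxy}-3-(4-methoxyphenyl)acrylic acid (racemic axis) | OC(=O)/C=C(\Oc1cc(OCc2ccccc2)cc(OCc2ccccc2)c1-c1c(O)c2c(=O)cc(-c3ccc(OC)cc3)oc2cc1OC(C)C)c1ccc(OC)cc1 | intermediate
27 | mixed anhydride of 26 and trifluoroacetic acid | FC(F)(F)C(=O)OC(=O)/C=C(\Oc1cc(OCc2ccccc2)cc(OCc2ccccc2)c1-c1c(O)c2c(=O)cc(-c3ccc(OC)cc3)oc2cc1OC(C)C)c1ccc(OC)cc1 | intermediate
28 | 5'',7''-bis(benzyloxy)-5-hydroxy-7-isopropoxy-4',4'''-dimethoxy-6,8''-biflavone (racemic axis) | COc1ccc(-c2cc(=O)c3c(O)c(-c4c(OCc5ccccc5)cc(OCc5ccccc5)c5c(=O)cc(-c6ccc(OC)cc6)oc45)c(OC(C)C)cc3o2)cc1 | intermediate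
29 | 5,7,5'',7''-tetrahydroxy-4',4'''-dimethoxy-6,8''-biflavone (6,8''-biacacetin, CNP0226117.0) | COc1ccc(-c2cc(=O)c3c(O)c(-c4c(O)cc(O)c5c(=O)cc(-c6ccc(OC)cc6)oc45)c(O)cc3o2)cc1 | target

Total step count: 14.
Longest linear sequence: 11 steps (steps 1–4, then 8–14). The pyranone branch (steps 5–7) joins at step 8.

Steps most likely to fail

1. Step 9 (key step).
- What may go wrong: the ketene may be consumed by dimerisation, or by attack of the neighbouring acetal or benzyl ether oxygen, faster than it closes on the cross-conjugated pyranone alkene. A prototropic shift of C4–H may also move the ring double bond into conjugation with the pyranone, which leaves a cyclobutenone without an open closure site.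
- Fallback: the biaryl bond is made on an intact flavone by Suzuki–Miyaura coupling. The fallback sets out from 2, which is lithiated to 4 as in step 2 and quenched with iPrOBpin to give 2-[2,4-bis(benzyloxy)-6-(methoxymethoxy)phenyl]-4,4,5,5-tetramethyl-1,3,2-dioxaborolane F1. Purchased acacetin F2 is alkylated at its non-chelated 7-OH (2-bromopropane, K2CO3, DMF) to 5-hydroxy-7-isopropoxy-4'-methoxyflavone F3. This is iodinated ortho to the free 5-OH (BnNMe3ICl2, CaCO3, CH2Cl2–MeOH) to 5-hydroxy-6-iodo-7-isopropoxy-4'-methoxyflavone F4. Coupling of F1 with F4 (Pd(OAc)2, SPhos, K3PO4, toluene–H2O, 90 °C) comes back to the route at 22.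

2. Step 8.
- What may go wrong: transfer of the electron-poor pyranyl group from tin to palladium may be so slow that protodestannylation and thermal or palladium-induced decay of the chloride win.
- Fallback: zinc replaces tin in a Negishi coupling. The fallback sets out from 17 and 10. Insertion of zinc into the carbon–iodine bond of 17 (Zn dust, LiCl, THF, 25 °C) gives amine-free [6-(4-methoxyphenyl)-4-oxo-4H-pyran-2-yl]zinc iodide F5. This transmetalates far faster and is coupled with 10 at room temperature (Pd2(dba)3, P(2-furyl)3, THF). The fallback comes back to the route at 19, and step 7 falls away.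

3. Step 11.
- What may go wrong: conjugate addition of a phenoxide hemmed in by the biaryl axis to an alkynoate deactivated by its anisyl donor may be sluggish. That leaves room for reversal of the addition, attack by the 5-OH or base-induced decay of the alkynoate.
- Fallback: the carbon–carbon bond is made first, by the classical chalcone route. The fallback sets out from 23. C-acetylation with Ac2O and BF3·OEt2, guided to C4a'' by boron chelation with the free phenol, gives 6-[3-acetyl-4,6-bis(benzyloxy)-2-hydroxyphenyl]-5-hydroxy-7-isopropoxy-4'-methoxyflavone F6. Claisen–Schmidt condensation with 4-methoxybenzaldehyde (KOH, EtOH, rt) gives the (E)-2'-hydroxychalcone F7. Oxidative cyclisation (catalytic I2, DMSO, 120 °C) closes O1''–C2''. The fallback comes back to the route at 28 and replaces steps 11–13.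

Further compounds
F1 | step 9 | 2-[2,4-bis(benzyloxy)-6-(methoxymethoxy)phenyl]-4,4,5,5-tetramethyl-1,3,2-dioxaborolane | CC1(C)OB(c2c(OCOC)cc(OCc3ccccc3)cc2OCc2ccccc2)OC1(C)C
F2 | step 9 | acacetin (purchased) | COc1ccc(-c2cc(=O)c3c(O)cc(O)cc3o2)cc1
F3 | step 9 | 5-hydroxy-7-isopropoxy-4'-methoxyflavone | COc1ccc(-c2cc(=O)c3c(O)cc(OC(C)C)cc3o2)cc1
F4 | step 9 | 5-hydroxy-6-iodo-7-isopropoxy-4'-methoxyflavone | COc1ccc(-c2cc(=O)c3c(O)c(I)c(OC(C)C)cc3o2)cc1
F5 | step 8 | [6-(4-methoxyphenyl)-4-oxo-4H-pyran-2-yl]zinc iodide | COc1ccc(-c2cc(=O)cc([Zn]I)o2)cc1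
F6 | step 11 | 6-[3-acetyl-4,6-bis(benzyloxy)-2-hydroxyphenyl]-5-hydroxy-7-isopropoxy-4'-methoxyflavone | COc1ccc(-c2cc(=O)c3c(O)c(-c4c(O)c(C(C)=O)c(OCc5ccccc5)cc4OCc4ccccc4)c(OC(C)C)cc3o2)cc1
F7 | step 11 | (E)-1-{4,6-bis(benzyloxy)-2-hydroxy-3-[5-hydroxy-7-isopropoxy-2-(4-methoxyphenyl)-4-oxo-4H-chromen-6-yl]phenyl}-3-(4-methoxyphenyl)prop-2-en-1-one | COc1ccc(/C=C/C(=O)c2c(O)c(-c3c(O)c4c(=O)cc(-c5ccc(OC)cc5)oc4cc3OC(C)C)c(OCc3ccccc3)cc2OCc2ccccc2)cc1
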